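If the next run is to hold the purest target at the end, the charge of solid substrate has to be chosen among these flasks.

    solid substrate ⇌ dissolved substrate, rate k1*(cs1 - [dissolved substrate]) while solid is left; crystals form when [dissolved substrate] > cs1 (cs1 = 6.0 mM, k1 = 0.0158 h⁻¹)
    dissolved substrate + coupling partner ⇌ target (K2 = 3.8 L mol⁻¹, k2 = 0.242 L mol⁻¹ h⁻¹)
    dissolved substrate + target → side product (k3 = 0.955 L mol⁻¹ h⁻¹)
    coupling partner → decomposition product (k4 = 1.02 × 10⁻⁵ h⁻¹)
    target ⇌ isomer of the product (K5 = 0.220, k5 = 0.0258 h⁻¹)

| setting | spring | autumn | noon |
|---|---|---|---|
| solid substrate | 0.020 M | 0.060 M | 0.20 M |
| coupling partner | 1.30 equiv | 1.30 equiv | 1.30 equiv |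
| time | 50 h | 50 h | 50 h |

- share of target in all that became target or side product or isomer of the product for spring, autumn, noon, in this order
- the shape of the row from first to last (falls all the way / hardly changes / falls, then rises / rises all the way / rises, then falls)

- percent here means solid substrate units held: one side product counts as two
- solid substrate is a solid; its amount is given per volume of the solution
- at the start none of the solid substrate is in solution
- "hardly changes" means that all values lie within two and a half points (for a concentration: within two and a half percent of the largest)
- run time (spring): 50 h

Dissolution runs at 0.0948 mM h⁻¹ at most, so at most 4.74 mM dissolves in 50 h. That is less than the smallest charge and less than the coupling partner in spring. Solid therefore remains through the 50 h of each flask, and the coupling step is taken as pseudo-first-order in dissolved substrate, with the coupling partner held at its charge B.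

Write the share as S = 1/(1 + r + q), with r the isomer per target and q the side product units per target. A first round takes isomer in equilibrium, r = K, the equilibrium constant of the isomer step, and q = 0, which gives 82.0%.

The second round puts the lag back. Target and isomer relax with a time τ, the inverse of the forward and back rate constants summed, here 6.99 h, short against the run. For a steadily growing pool, the lag ratio, r = K(t − τ)/(t + Kτ), is 0.184. It contains no charge.

The third round estimates q, taking target and isomer as balanced with dissolved substrate. With G the coupling equilibrium constant times B, a fraction φ = 1/(1 + G(1 + K)) of the dissolved material stays free. Free substrate at the end is then a = c(1 − exp(−kφt)), with c the solubility and k the dissolution coefficient. If a and target grow in step, q = 2k′at/3, with k′ the side step's constant.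

This reckoning gives a = 3.04 mM in spring and 1.81 mM at noon. The shares are 78.1% for spring, 78.9% for autumn and 80.6% for noon. The spread of 2.5 percentage points sits just inside the margin for hardly changes, so purity gives little reason to raise the charge.

The forecast says 77.8%, 78.2% and 79.5%, hardly changes, holding that “The isomer lags the target by about 8 h”. Its noon share stands below the one reckoned here.

The simulation gives 78.2%, 78.6% and 79.8%, hardly changes. In spring the relaxation half-life of target and isomer by their own step alone, 4.84 h, is short against the 50 h and shorter than the 9.81 h at the asked time of the exchange between dissolved substrate, coupling partner and target by that step alone, and the lag ratio of 0.184 stands against a reading of 0.179 isomer per target at 50.0 h. In the noon flask, with ten times the charge, that reading at 50.0 h is 0.182.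

Its constants belong to no real substance.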